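**Plan**

- Retrosynthesis: the C2–H and C3–H bonds are cut first, taking the flavanone back to the planar flavone. Ring C is then cut at C4a–C4, C4–C3 and O1–C2 into an ortho-iodophenol, carbon monoxide and 4-ethynylanisole. The iodophenol goes back to 1,2,3,4-tetramethoxybenzene by removal of I and of OH (by way of CHO).
- Enabling feature: C4 is a single carbonyl carbon between C4a of ring A and C3, and O1 sits on the neighbouring ring A carbon C8a. Ring C can therefore be assembled from an iodophenol (C4a, C8a, O1), CO (C4) and an aryl alkyne (C3, C2 and ring B).
- Forward order: ring A is completed first (formylation, Dakin oxidation, iodination). Ring C is then closed onto it in one palladium-catalysed three-component operation that also brings in ring B. The C2=C3 bond is reduced last.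
- Stereochemistry: C2, the only stereocentre, is set by catalyst-controlled enantioselective hydrogenation of the flavone with a chiral Ru–NHC complex. Over-reduced flavan-4-ol is returned to the ketone by Dess–Martin oxidation in the same step.

Key step: step 4

Remark: 1,2,3,4-tetramethoxybenzene, 4-ethynylanisole and carbon monoxide are taken as catalogue chemicals.
Remark: the (R,R) enantiomer of the carbene ligand is written for step 5 on the assumption that it directs hydrogen to the face of C2 that gives the 2S product; if a first run shows the opposite sense, the (S,S) ligand is used with nothing else changed.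

**Route**

Step 1
Reactants: 1 1,2,3,4-tetramethoxybenzene
Product: 3 2,3,4,5-tetramethoxybenzaldehyde, via aryl iminium salt 2 (not isolated)
Conditions: POCl3, DMF, 0 °C to 80 °C; then H2O, 0 °C to rt
Reagents that add atoms: N,N-dimethylformamide, CN(C)C=O; water, O
Why: Vilsmeier–Haack formylation: the chloroiminium ion made from POCl3 and DMF attacks one of the two equivalent free positions of 1 (ortho and para to methoxy groups), the iminium salt 2 is hydrolysed on aqueous work-up, and the formyl group deactivates the ring against a second substitution.

Step 2
Reactants: 3 2,3,4,5-tetramethoxybenzaldehyde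
Product: 5 2,3,4,5-tetramethoxyphenol, via aryl formate 4 (not isolated)
Conditions: 30% aq H2O2, H2SO4 (cat.), MeOH, rt
Reagents that add atoms: hydrogen peroxide, OO
Why: Acid-catalysed Dakin oxidation (a Baeyer–Villiger-type rearrangement): the hydroperoxide adduct of the aldehyde rearranges with migration of the electron-rich aryl group, which the ortho and para methoxy groups favour over hydride migration, and formate 4 is cleaved by methanol under the same acid.

Step 3
Reactants: 5 2,3,4,5-tetramethoxyphenol
Product: 6 2-iodo-3,4,5,6-tetramethoxyphenol
Conditions: NIS, MeCN, 0 °C, dark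
Reagents that add atoms: N-iodosuccinimide, O=C1CCC(=O)N1I
Why: Electrophilic aromatic iodination: the phenol has a single unsubstituted ring carbon, ortho to the hydroxyl group and strongly activated, so the regiochemistry is fixed, and a mild iodonium donor at low temperature in a dry solvent is chosen to keep the electron-rich phenol from being oxidised.

Step 4
Reactants: 6 2-iodo-3,4,5,6-tetramethoxyphenol; 7 carbon monoxide; 8 4-ethynylanisole
Product: 11 5,6,7,8,4'-pentamethoxyflavone (tangeretin), via aryl ynone 9 (not isolated), via enaminone 10 (not isolated)
Conditions: PdCl2(PPh3)2 (5 mol %), Et2NH (solvent), CO (20 bar), 120 °C, autoclave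
Reagents that add atoms: none
Why: Zerovalent palladium, formed in the flask from PdCl2(PPh3)2, inserts into the C–I bond of 6, CO inserts to give the aroylpalladium iodide, and the acetylide of 8 (generated by Et2NH) is transferred and reductively eliminated, which forms C4a–C4 and C4–C3 in ynone 9 (a carbonylative Sonogashira coupling). Et2NH then adds to the alkyne carbon remote from the carbonyl to give enaminone 10, and the phenolic oxygen attacks that same carbon (the future C2) and expels the amine, forming O1–C2. The closest known reaction type is the palladium-catalysed carbonylative annulation of ortho-iodophenols with terminal alkynes to flavones in a secondary amine. Ring C closes in the 6-endo mode (6-endo-trig on the enaminone, equivalent to 6-endo-dig on the ynone) by addition–elimination, and no stereocentre is created. Two selectivities are needed: six-membered closure to the flavone rather than five-membered closure to the aurone, secured by the amine, which turns the ynone into a β-amino enone that is electrophilic only at C2; and carbonylative rather than direct coupling, secured by the CO pressure and by the two ortho substituents (OH and OMe) of the arylpalladium intermediate, which slow acetylide transfer relative to CO insertion. The position of ring fusion is fixed by 6 itself, since the iodine sits on the only carbon ortho to the hydroxyl group.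

Step 5
Reactants: 11 5,6,7,8,4'-pentamethoxyflavone
Product: 13 (2S)-5,6,7,8,4'-pentamethoxyflavanone, via cis-flavan-4-ol 12 (not isolated)
Conditions: Ru(cod)(2-methylallyl)2 (5 mol %), (R,R)-SINpEt·HBF4 (1,3-bis[(1R)-1-(naphthalen-1-yl)ethyl]-4,5-dihydroimidazolium tetrafluoroborate, 10 mol %), KOtBu (15 mol %), premixed in hexane at 70 °C; then 11, toluene, H2 (100 bar), rt; filter through silica, concentrate; then DMP, CH2Cl2, rt
Reagents that add atoms: none
Why: Enantioselective hydrogenation of the C2=C3 bond of a flavone with a chiral Ru–NHC catalyst: the C2-symmetric carbene ligands make the two faces of the planar pyranone unequal, so hydrogen is delivered to one face of C2 under catalyst control to give the 2S centre; the part of the ketone that is reduced further to the cis alcohol 12 keeps its C2 configuration, and Dess–Martin oxidation of the crude mixture returns it to ketone 13 under non-basic conditions that neither open ring C nor epimerise C2.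

**Compound list**

1 | 1,2,3,4-tetramethoxybenzene | COc1ccc(OC)c(OC)c1OC | starting material
2 | N,N-dimethyl-1-(2,3,4,5-tetramethoxyphenyl)methaniminium dichlorophosphate | COc1cc(C=[N+](C)C)c(OC)c(OC)c1OC.[O-]P(Cl)(Cl)=O | intermediate
3 | 2,3,4,5-tetramethoxybenzaldehyde | COc1cc(C=O)c(OC)c(OC)c1OC | intermediate
4 | 2,3,4,5-tetramethoxyphenyl formate | COc1cc(OC=O)c(OC)c(OC)c1OC | intermediate
5 | 2,3,4,5-tetramethoxyphenol | COc1cc(O)c(OC)c(OC)c1OC | intermediate
6 | 2-iodo-3,4,5,6-tetramethoxyphenol | COc1c(O)c(I)c(OC)c(OC)c1OC | intermediate
7 | carbon monoxide | [C-]#[O+] | starting material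
8 | 4-ethynylanisole | C#Cc1ccc(OC)cc1 | starting material
9 | 1-(2-hydroxy-3,4,5,6-tetramethoxyphenyl)-3-(4-methoxyphenyl)prop-2-yn-1-one | COc1ccc(C#CC(=O)c2c(O)c(OC)c(OC)c(OC)c2OC)cc1 | intermediate
10 | (E)-3-(diethylamino)-1-(2-hydroxy-3,4,5,6-tetramethoxyphenyl)-3-(4-methoxyphenyl)prop-2-en-1-one | CCN(CC)/C(=C/C(=O)c1c(O)c(OC)c(OC)c(OC)c1OC)c1ccc(OC)cc1 | intermediate
11 | 5,6,7,8,4'-pentamethoxyflavone (tangeretin) | COc1ccc(-c2cc(=O)c3c(OC)c(OC)c(OC)c(OC)c3o2)cc1 | intermediate
12 | (2S,4S)-5,6,7,8-tetramethoxy-2-(4-methoxyphenyl)chroman-4-ol (2,4-cis) | COc1ccc([C@@H]2C[C@H](O)c3c(OC)c(OC)c(OC)c(OC)c3O2)cc1 | intermediate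
13 | (2S)-5,6,7,8,4'-pentamethoxyflavanone | COc1ccc([C@@H]2CC(=O)c3c(OC)c(OC)c(OC)c(OC)c3O2)cc1 | target

**Step count and risks**

Total step count: 5. Longest linear sequence: 5 steps (1 to 13).

The three steps most likely to fail:

Step 4. Oxidative addition at the electron-rich C–I bond, which has two ortho substituents, may be sluggish. The aroylpalladium intermediate may be intercepted by Et2NH to give an amide. Coupling without CO uptake followed by five-membered closure may also compete. The fallback sets out from 5 and comes back to the route at 11. Phenol 5 is C-acetylated at its one free position (AcOH, BF3·OEt2, 80 °C, Fries-type acylation) to give 1-(2-hydroxy-3,4,5,6-tetramethoxyphenyl)ethanone F1. Claisen–Schmidt condensation with 4-methoxybenzaldehyde (KOH, EtOH, rt) should give the 2'-hydroxychalcone (E)-1-(2-hydroxy-3,4,5,6-tetramethoxyphenyl)-3-(4-methoxyphenyl)prop-2-en-1-one F2. Oxidative cyclisation (I2 cat., DMSO, 130 °C) then closes ring C to flavone 11.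

Step 5. Facial selectivity at C2 may be poor, conversion of the electron-rich flavone with its methoxy group next to the carbonyl may be incomplete, or an aromatic ring may be hydrogenated. The fallback sets out from 11 and comes back at 13. Conjugate transfer hydrogenation without stereocontrol (HCO2NH4, Pd/C (palladium on carbon), MeOH, reflux, stopped at the ketone stage) should give racemic 5,6,7,8,4'-pentamethoxyflavanone F3. Kinetic resolution by asymmetric transfer hydrogenation follows (RhCl[(R,R)-TsDPEN](C5Me5) or its enantiomer, whichever reduces the 2R ketone faster, HCO2H/Et3N, EtOAc, rt). It should convert the 2R enantiomer into (2R,4R)-5,6,7,8-tetramethoxy-2-(4-methoxyphenyl)chroman-4-ol F4 and leave the 2S ketone 13, which is separated by chromatography.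

Step 3. The electron-rich phenol may be oxidised by the iodonium source (quinone formation or oxidative coupling) instead of being substituted. The fallback sets out from 3 and comes back at 6, so that the free phenol never meets an electrophilic iodine reagent. Aldehyde 3 is iodinated at its single free position (I2, AgOCOCF3, CH2Cl2, rt) to give 2-iodo-3,4,5,6-tetramethoxybenzaldehyde F5. Dakin oxidation under the conditions of step 2 then passes through 2-iodo-3,4,5,6-tetramethoxyphenyl formate F6, which is methanolysed in the flask to iodophenol 6.

**Further compounds**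

F1 | step 4 | 1-(2-hydroxy-3,4,5,6-tetramethoxyphenyl)ethanone | CC(=O)c1c(O)c(OC)c(OC)c(OC)c1OC
F2 | step 4 | (E)-1-(2-hydroxy-3,4,5,6-tetramethoxyphenyl)-3-(4-methoxyphenyl)prop-2-en-1-one | COc1ccc(/C=C/C(=O)c2c(O)c(OC)c(OC)c(OC)c2OC)cc1
F3 | step 5 | racemic 5,6,7,8,4'-pentamethoxyflavanone | COc1ccc(C2CC(=O)c3c(OC)c(OC)c(OC)c(OC)c3O2)cc1
F4 | step 5 | (2R,4R)-5,6,7,8-tetramethoxy-2-(4-methoxyphenyl)chroman-4-ol | COc1ccc([C@H]2C[C@@H](O)c3c(OC)c(OC)c(OC)c(OC)c3O2)cc1
F5 | step 3 | 2-iodo-3,4,5,6-tetramethoxybenzaldehyde | COc1c(I)c(C=O)c(OC)c(OC)c1OC
F6 | step 3 | 2-iodo-3,4,5,6-tetramethoxyphenyl formate | COc1c(I)c(OC=O)c(OC)c(OC)c1OC
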